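**Retrosynthetic overview**

- The target is reached by deprotection of 30. The C4–CH2–aryl unit comes from copper-catalysed opening of spiro-epoxide 27 at its CH2 by Grignard reagent 29, and 27 from ketone 25 by methylenation and peracid attack on the face away from the C2 and C3 substituents (sets C4).
- Feature the strategy rests on: in the oxolane (O1, C2 aryl, C3 bearing C9H2O, C4 carbinol, C5H2) the O1–C5 bond is a CH2–O bond directly beside C4. With C4 as a ketone, a C5 carbenoid can insert into the O–H bond of the C2 hydroxyl of the open-chain syn-aldol 24.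
- 24 comes from an Evans syn-aldol of imide 17 with aldehyde 11 (sets oxolane C2 and C3), followed by TES protection, LiOOH cleavage, acid chloride, CH2N2 and desilylation.
- The cis-dihydrobenzofuran of 11 comes from an enantioselective rhodium-carbenoid 1,5-C–H insertion of aryldiazoacetate 6, itself built from 4-bromo-2-methoxyphenol and a vanillyl chloride.
- Ring order: the dihydrofuran ring of the benzofuran first (step 5), the oxolane second (step 17). O9 is carried as a TIPS ether, not a benzyl ether, so that no ether oxygen able to form a five-membered oxonium ylide with a migrating benzyl group sits next to the carbenoid.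

Key step: step 17

**Remarks before the steps**

- Reading of the target: the SMILES fixes a 2,3-cis dihydrobenzofuran (2R,3R) and an oxolane (2R,3R,4S) in which the aryl group (C2), CH2OH (C3) and arylmethyl group (C4) lie on one face and the C4 hydroxyl on the other.
- Assumption: Rh2(S-PTTL)4 is taken to induce the (2R,3S)-cis sense in step 5; should the sense be the opposite, Rh2(R-PTTL)4 is used with no other change.
- Locants used throughout for the oxolane: O1, C2 (aryl), C3 (bears C9H2–O9), C4, C5.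
- "ArD" stands for the (2R,3R)-2-[4-(benzyloxy)-3-methoxyphenyl]-7-methoxy-3-({[tri(propan-2-yl)silyl]oxy}methyl)-2,3-dihydro-1-benzofuran-5-yl group (2,3-cis). TIPS = tri(propan-2-yl)silyl, TES = triethylsilyl.

**Route**

Step 1
Reactants: 1 [4-(benzyloxy)-3-methoxyphenyl]methanol
Product: 2 1-(benzyloxy)-4-(chloromethyl)-2-methoxybenzene
Conditions: SOCl2, CH2Cl2, 0 °C → rt
Reagents that add atoms: thionyl chloride, ClS(Cl)=O
Why: Chlorodehydroxylation of an activated benzylic alcohol through its chlorosulfite should give the stable crystalline chloride.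

Step 2
Reactants: 3 4-bromo-2-methoxyphenol
Product: 4 4-bromo-2-iodo-6-methoxyphenol
Conditions: NaI, NaOH, NaOCl (aq.), MeOH, 0 °C
Reagents that add atoms: sodium iodide, [Na+].[I-]
Why: Electrophilic aromatic iodination of the phenoxide should occur at the only free position ortho to O–, the para position being blocked by bromine.

Step 3
Reactants: 4 4-bromo-2-iodo-6-methoxyphenol; 2 1-(benzyloxy)-4-(chloromethyl)-2-methoxybenzene
Product: 5 1-(benzyloxy)-4-[(4-bromo-2-iodo-6-methoxyphenoxy)methyl]-2-methoxybenzene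
Conditions: K2CO3, DMF, 50 °C
Reagents that add atoms: none
Why: Williamson etherification of a phenoxide with a reactive benzylic chloride is reliable even for a 2,6-disubstituted phenol.

Step 4
Reactants: 5 1-(benzyloxy)-4-[(4-bromo-2-iodo-6-methoxyphenoxy)methyl]-2-methoxybenzene
Product: 6 ethyl 2-(2-{[4-(benzyloxy)-3-methoxyphenyl]methoxy}-5-bromo-3-methoxyphenyl)-2-diazoacetate
Conditions: ethyl diazoacetate, Pd(PPh3)4 (5 mol %), Ag2CO3 (0.5 equiv), Et3N, toluene, rt
Reagents that add atoms: ethyl diazoacetate, CCOC(=O)C=[N+]=[N-]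
Why: This is the known cross-coupling of aryl iodides with ethyl diazoacetate under zerovalent palladium catalysis, which arylates the diazo carbon with the N2 group retained, and oxidative addition at room temperature should select C–I over C–Br.

Step 5
Reactants: 6 ethyl 2-(2-{[4-(benzyloxy)-3-methoxyphenyl]methoxy}-5-bromo-3-methoxyphenyl)-2-diazoacetate
Product: 7 ethyl (2R,3S)-2-[4-(benzyloxy)-3-methoxyphenyl]-5-bromo-7-methoxy-2,3-dihydro-1-benzofuran-3-carboxylate (2,3-cis)
Conditions: Rh2(S-PTTL)4 (PTTL = N-phthaloyl-tert-leucinate, 2 mol %), toluene, −60 °C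
Reagents that add atoms: none
Why: Enantioselective intramolecular 1,5-C–H insertion of a donor/acceptor rhodium carbenoid into the ArO–CH2–aryl bond is the known route to cis-2-aryl-2,3-dihydrobenzofuran-3-carboxylates, the chiral divalent rhodium carboxylate setting both new centres (C2 R, C3 S) with the cis relationship as the kinetic outcome.

Step 6
Reactants: 7 ethyl (2R,3S)-2-[4-(benzyloxy)-3-methoxyphenyl]-5-bromo-7-methoxy-2,3-dihydro-1-benzofuran-3-carboxylate
Product: 8 [(2R,3R)-2-[4-(benzyloxy)-3-methoxyphenyl]-5-bromo-7-methoxy-2,3-dihydro-1-benzofuran-3-yl]methanol (2,3-cis)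
Conditions: DIBAL-H (i-Bu2AlH), CH2Cl2, −78 → −40 °C; Rochelle salt work-up
Reagents that add atoms: none
Why: Ester reduction by an aluminium hydride under non-basic, cold conditions should leave the epimerisable C3 centre and the aryl bromide untouched (the descriptor at C3 changes only by priority).

Step 7
Reactants: 8 [(2R,3R)-2-[4-(benzyloxy)-3-methoxyphenyl]-5-bromo-7-methoxy-2,3-dihydro-1-benzofuran-3-yl]methanol
Product: 9 {[(2R,3R)-2-[4-(benzyloxy)-3-methoxyphenyl]-5-bromo-7-methoxy-2,3-dihydro-1-benzofuran-3-yl]methoxy}tri(propan-2-yl)silane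
Conditions: TIPSCl, imidazole, DMF, rt
Reagents that add atoms: chlorotri(propan-2-yl)silane, CC(C)[Si](Cl)(C(C)C)C(C)C
Why: Silylation of a primary alcohol gives an ether that survives organolithium, peroxide, Grignard and buffered-fluoride steps and can later be told apart from a TES ether.

Step 8
Reactants: 9 {[(2R,3R)-2-[4-(benzyloxy)-3-methoxyphenyl]-5-bromo-7-methoxy-2,3-dihydro-1-benzofuran-3-yl]methoxy}tri(propan-2-yl)silane
Product: 11 (2R,3R)-2-[4-(benzyloxy)-3-methoxyphenyl]-7-methoxy-3-({[tri(propan-2-yl)silyl]oxy}methyl)-2,3-dihydro-1-benzofuran-5-carbaldehyde (ArD–CHO), via aryllithium 10 (not isolated)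
Conditions: n-BuLi, THF, −78 °C; DMF, −78 → 0 °C; H2O
Reagents that add atoms: N,N-dimethylformamide, CN(C)C=O
Why: Bromine–lithium exchange followed by formylation with DMF (Bouveault) is faster than any deprotonation at −78 °C and should leave the silyl and benzyl ethers intact.

Step 9
Reactants: 12 propane-1,3-diol
Product: 13 3-{[tri(propan-2-yl)silyl]oxy}propan-1-ol
Conditions: NaH (1 equiv), THF, rt; then TIPSCl
Reagents that add atoms: chlorotri(propan-2-yl)silane, CC(C)[Si](Cl)(C(C)C)C(C)C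
Why: Monosilylation of a symmetrical diol through its sparingly soluble monosodium alkoxide is a standard way to desymmetrise 1,n-diols.

Step 10
Reactants: 13 3-{[tri(propan-2-yl)silyl]oxy}propan-1-ol
Product: 14 3-{[tri(propan-2-yl)silyl]oxy}propanoic acid
Conditions: TEMPO (cat.), PhI(OAc)2, MeCN–H2O, rt
Reagents that add atoms: water, O
Why: Nitroxyl-catalysed oxidation of a primary alcohol through the aldehyde hydrate gives the acid under conditions that a TIPS ether tolerates.

Step 11
Reactants: 14 3-{[tri(propan-2-yl)silyl]oxy}propanoic acid; 15 (4R)-4-benzyl-1,3-oxazolidin-2-one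
Product: 17 (4R)-4-benzyl-3-(3-{[tri(propan-2-yl)silyl]oxy}propanoyl)-1,3-oxazolidin-2-one, via pivalic mixed anhydride 16 (not isolated)
Conditions: PivCl, Et3N, THF, −20 °C; then 15, LiCl, −20 °C → rt
Reagents that add atoms: none
Why: N-Acylation of the oxazolidinone by a pivalic mixed anhydride with LiCl/Et3N is a standard one-pot imide synthesis, attack occurring at the less hindered carbonyl.

Step 12
Reactants: 17 (4R)-4-benzyl-3-(3-{[tri(propan-2-yl)silyl]oxy}propanoyl)-1,3-oxazolidin-2-one; 11 ArD–CHO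
Product: 19 (4R)-4-benzyl-3-[(2R,3R)-3-ArD-3-hydroxy-2-({[tri(propan-2-yl)silyl]oxy}methyl)propanoyl]-1,3-oxazolidin-2-one (syn), via Z-boron enolate 18 (not isolated)
Conditions: Bu2BOTf, i-Pr2NEt, CH2Cl2, 0 °C; then 11, −78 → 0 °C; pH 7 buffer, MeOH, H2O2
Reagents that add atoms: none
Why: In this Evans syn-aldol the covalent Z-boron enolate (not prone to β-elimination of the silyloxy group) reacts through a Zimmerman–Traxler chair on the face away from the auxiliary benzyl group, which sets the future oxolane C2 (R) and C3 (R) as the syn pair, and the adduct of any residual enantiomer of 11 is a separable diastereomer.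

Step 13
Reactants: 19 syn-aldol adduct
Product: 20 (4R)-4-benzyl-3-[(2R,3R)-3-ArD-3-[(triethylsilyl)oxy]-2-({[tri(propan-2-yl)silyl]oxy}methyl)propanoyl]-1,3-oxazolidin-2-one
Conditions: TESOTf, 2,6-lutidine, CH2Cl2, −78 °C
Reagents that add atoms: triethylsilyl trifluoromethanesulfonate, CC[Si](CC)(CC)OS(=O)(=O)C(F)(F)F
Why: Buffered silylation masks the benzylic hydroxyl (blocking retro-aldol and β-lactone formation in the next steps) with a group far more labile to fluoride than the two primary TIPS ethers.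

Step 14
Reactants: 20 TES-protected aldol adduct
Product: 21 (2R,3R)-3-ArD-3-[(triethylsilyl)oxy]-2-({[tri(propan-2-yl)silyl]oxy}methyl)propanoic acid
Conditions: LiOH, H2O2, THF–H2O, 0 °C; Na2SO3; HCl to pH 4
Reagents that add atoms: hydrogen peroxide, OO
Why: Lithium hydroperoxide cleaves the exocyclic imide carbonyl selectively without epimerising the α-centre, and sulfite reduces the peracid to the acid.

Step 15
Reactants: 21 (2R,3R)-3-ArD-3-[(triethylsilyl)oxy]-2-({[tri(propan-2-yl)silyl]oxy}methyl)propanoic acid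
Product: 23 (3R,4R)-4-ArD-1-diazo-4-[(triethylsilyl)oxy]-3-({[tri(propan-2-yl)silyl]oxy}methyl)butan-2-one, via acid chloride 22 (not isolated)
Conditions: 1-chloro-N,N,2-trimethylprop-1-en-1-amine, CH2Cl2, 0 °C → rt; then CH2N2 (excess), Et2O, 0 °C
Reagents that add atoms: diazomethane, C=[N+]=[N-]
Why: The acid chloride is formed under neutral conditions (no HCl, no amine, hence no ketene and no epimerisation) and acylates diazomethane in the classical diazoketone synthesis, a second equivalent of CH2N2 taking up the HCl.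

Step 16
Reactants: 23 TES-protected diazoketone
Product: 24 (3R,4R)-4-ArD-1-diazo-4-hydroxy-3-({[tri(propan-2-yl)silyl]oxy}methyl)butan-2-one (syn)
Conditions: TBAF, AcOH (1:1), THF, 0 °C
Reagents that add atoms: none
Why: Acetic-acid-buffered fluoride should remove the secondary TES ether well before the primary TIPS ethers, and the buffer suppresses retro-aldol cleavage and E1cB loss of the β-silyloxy group while leaving the diazoketone intact.

Step 17
Reactants: 24 (3R,4R)-4-ArD-1-diazo-4-hydroxy-3-({[tri(propan-2-yl)silyl]oxy}methyl)butan-2-one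
Product: 25 (2R,3R)-2-ArD-3-({[tri(propan-2-yl)silyl]oxy}methyl)oxolan-4-one (2,3-cis)
Conditions: Rh2(OAc)4 (1 mol %), CH2Cl2, rt, slow addition of 24
Reagents that add atoms: none
Why: Rh2(OAc)4 extrudes N2 from 24 to give an electrophilic divalent rhodium carbenoid at C5, a lone pair of the C2 hydroxyl adds to it to form a metal-associated oxonium ylide, and a 1,2-proton shift releases the catalyst with the O1–C5 bond in place. The closest known reaction type is the intramolecular O–H insertion of aldol-derived hydroxy diazoketones to tetrahydrofuran-3-ones under divalent rhodium carboxylate catalysis. The oxolane closes as a five-membered ring by O–C bond formation, the oxygen attacking the carbenoid carbon exo to the Rh=C bond, with C4 already at the ketone level. No stereocentre is created; since C2 and C3 keep all four of their bonds, the syn relationship of 24 is carried over unchanged as the 2,3-cis relationship of 25, which an acid-mediated closure by way of a C2 benzylic cation could not promise. The step needs O–H insertion to win over Buchner addition to the electron-rich C2 aryl ring, over oxonium ylide formation at ether oxygens and over carbenoid dimerisation: the free hydroxyl is the only unhindered Lewis-basic site at five-ring distance, O9 is a bulky TIPS ether in place of a benzyl ether (which could give a five-membered oxonium ylide and a [1,2]-benzyl shift), and slow addition keeps the diazo concentration low. The neutral, base-free medium protects the epimerisable C3 beside the new ketone, and 25 is taken on after filtration only.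

Step 18
Reactants: 25 (2R,3R)-2-ArD-3-({[tri(propan-2-yl)silyl]oxy}methyl)oxolan-4-one
Product: 26 (2R,3R)-2-ArD-4-methylidene-3-({[tri(propan-2-yl)silyl]oxy}methyl)oxolane
Conditions: Cp2TiMe2, toluene, 65 °C, dark
Reagents that add atoms: dimethyltitanocene, C[Ti](C)(C1C=CC=C1)C1C=CC=C1
Why: Petasis methylenation through Cp2Ti=CH2 is non-basic, so the enolisable ketone should be converted without C3 epimerisation or β-elimination of the silyloxy group, which a phosphorus ylide would risk.

Step 19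
Reactants: 26 (2R,3R)-2-ArD-4-methylidene-3-({[tri(propan-2-yl)silyl]oxy}methyl)oxolane
Product: 27 (3R,6R,7R)-6-ArD-7-({[tri(propan-2-yl)silyl]oxy}methyl)-1,5-dioxaspiro[2.4]heptane (epoxide oxygen trans to the C6 and C7 substituents)
Conditions: m-CPBA, NaHCO3, CH2Cl2, 0 °C
Reagents that add atoms: 3-chloroperoxybenzoic acid, OOC(=O)c1cccc(Cl)c1
Why: Prilezhaev epoxidation of the 1,1-disubstituted alkene should occur on the ring face opposite the cis-disposed C3 silyloxymethyl and C2 aryl groups, which places the epoxide oxygen (the future C4 hydroxyl) trans to them and sets C4.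

Step 20
Reactants: 3 4-bromo-2-methoxyphenol
Product: 28 1-(benzyloxy)-4-bromo-2-methoxybenzene
Conditions: BnBr, K2CO3, acetone, reflux
Reagents that add atoms: benzyl bromide, BrCc1ccccc1
Why: Williamson benzylation of the phenol gives a protecting group that tolerates Grignard formation and is removed last by mild hydrogenolysis.

Step 21
Reactants: 28 1-(benzyloxy)-4-bromo-2-methoxybenzene; 27 spiro-epoxide
Product: 30 (2R,3R,4S)-2-ArD-4-{[4-(benzyloxy)-3-methoxyphenyl]methyl}-3-({[tri(propan-2-yl)silyl]oxy}methyl)oxolan-4-ol, via arylmagnesium bromide 29 (not isolated)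
Conditions: Mg, THF; then CuI (10 mol %), 27, THF, −30 → 0 °C; H2O
Reagents that add atoms: none
Why: Copper-catalysed SN2 opening of a 2,2-disubstituted epoxide by an aryl Grignard reagent occurs at the CH2 terminus, so the C4–O bond and its configuration are untouched and the arylmethyl group ends up cis to C9 and to the C2 aryl group.

Step 22
Reactants: 30 bis-TIPS ether
Product: 31 (2R,3R,4S)-2-[(2R,3R)-2-[4-(benzyloxy)-3-methoxyphenyl]-3-(hydroxymethyl)-7-methoxy-2,3-dihydro-1-benzofuran-5-yl]-4-{[4-(benzyloxy)-3-methoxyphenyl]methyl}-3-(hydroxymethyl)oxolan-4-ol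
Conditions: TBAF, THF, rt
Reagents that add atoms: none
Why: Fluoride desilylation frees both primary alcohols under conditions to which the benzylic ring ethers and aryl benzyl ethers are inert.

Step 23
Reactants: 31 triol bis(benzyl ether)
Product: 32 (2R,3R,4S)-2-[(2R,3R)-2-(4-hydroxy-3-methoxyphenyl)-3-(hydroxymethyl)-7-methoxy-2,3-dihydro-1-benzofuran-5-yl]-4-[(4-hydroxy-3-methoxyphenyl)methyl]-3-(hydroxymethyl)oxolan-4-ol (CNP0284796.1)
Conditions: H2 (1 atm), 10 % Pd/C, EtOAc–MeOH, rt
Reagents that add atoms: none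
Why: Hydrogenolysis of the two aryl benzyl ethers is fast under neutral conditions and should be complete before the hindered, electron-rich benzylic C–O bonds of the oxolane and dihydrobenzofuran rings react.

**Compound list**

1 | [4-(benzyloxy)-3-methoxyphenyl]methanol | COc1cc(CO)ccc1OCc1ccccc1 | starting material
2 | 1-(benzyloxy)-4-(chloromethyl)-2-methoxybenzene | COc1cc(CCl)ccc1OCc1ccccc1 | intermediate
3 | 4-bromo-2-methoxyphenol | COc1cc(Br)ccc1O | starting material
4 | 4-bromo-2-iodo-6-methoxyphenol | COc1cc(Br)cc(I)c1O | intermediate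
5 | 1-(benzyloxy)-4-[(4-bromo-2-iodo-6-methoxyphenoxy)methyl]-2-methoxybenzene | COc1cc(Br)cc(I)c1OCc1ccc(OCc2ccccc2)c(OC)c1 | intermediate
6 | ethyl 2-(2-{[4-(benzyloxy)-3-methoxyphenyl]methoxy}-5-bromo-3-methoxyphenyl)-2-diazoacetate | CCOC(=O)C(=[N+]=[N-])c1cc(Br)cc(OC)c1OCc1ccc(OCc2ccccc2)c(OC)c1 | intermediate
7 | ethyl (2R,3S)-2-[4-(benzyloxy)-3-methoxyphenyl]-5-bromo-7-methoxy-2,3-dihydro-1-benzofuran-3-carboxylate (cis) | Brc3cc(OC)c4c(c3)[C@H](C(=O)OCC)[C@H](c3ccc(OCc5ccccc5)c(OC)c3)O4 | intermediate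
8 | [(2R,3R)-2-[4-(benzyloxy)-3-methoxyphenyl]-5-bromo-7-methoxy-2,3-dihydro-1-benzofuran-3-yl]methanol (cis) | Brc3cc(OC)c4c(c3)[C@H](CO)[C@H](c3ccc(OCc5ccccc5)c(OC)c3)O4 | intermediate
9 | {[(2R,3R)-2-[4-(benzyloxy)-3-methoxyphenyl]-5-bromo-7-methoxy-2,3-dihydro-1-benzofuran-3-yl]methoxy}tri(propan-2-yl)silane | Brc3cc(OC)c4c(c3)[C@H](CO[Si](C(C)C)(C(C)C)C(C)C)[C@H](c3ccc(OCc5ccccc5)c(OC)c3)O4 | intermediate
10 | aryllithium from 9 (5-lithio compound) | [Li]c3cc(OC)c4c(c3)[C@H](CO[Si](C(C)C)(C(C)C)C(C)C)[C@H](c3ccc(OCc5ccccc5)c(OC)c3)O4 | intermediate (not isolated)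
11 | (2R,3R)-2-[4-(benzyloxy)-3-methoxyphenyl]-7-methoxy-3-({[tri(propan-2-yl)silyl]oxy}methyl)-2,3-dihydro-1-benzofuran-5-carbaldehyde (ArD–CHO) | O=Cc3cc(OC)c4c(c3)[C@H](CO[Si](C(C)C)(C(C)C)C(C)C)[C@H](c3ccc(OCc5ccccc5)c(OC)c3)O4 | intermediate
12 | propane-1,3-diol | OCCCO | starting material
13 | 3-{[tri(propan-2-yl)silyl]oxy}propan-1-ol | OCCCO[Si](C(C)C)(C(C)C)C(C)C | intermediate
14 | 3-{[tri(propan-2-yl)silyl]oxy}propanoic acid | OC(=O)CCO[Si](C(C)C)(C(C)C)C(C)C | intermediate
15 | (4R)-4-benzyl-1,3-oxazolidin-2-one | O=C1N[C@H](Cc2ccccc2)CO1 | starting material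
16 | 2,2-dimethylpropanoic 3-{[tri(propan-2-yl)silyl]oxy}propanoic anhydride | CC(C)(C)C(=O)OC(=O)CCO[Si](C(C)C)(C(C)C)C(C)C | intermediate (not isolated)
17 | (4R)-4-benzyl-3-(3-{[tri(propan-2-yl)silyl]oxy}propanoyl)-1,3-oxazolidin-2-one | O=C(CCO[Si](C(C)C)(C(C)C)C(C)C)N1[C@H](Cc2ccccc2)COC1=O | intermediate
18 | Z-dibutylboron enolate of 17 | CCCCB(CCCC)O/C(N1[C@H](Cc2ccccc2)COC1=O)=C\CO[Si](C(C)C)(C(C)C)C(C)C | intermediate (not isolated)
19 | (4R)-4-benzyl-3-[(2R,3R)-3-ArD-3-hydroxy-2-({[tri(propan-2-yl)silyl]oxy}methyl)propanoyl]-1,3-oxazolidin-2-one | O[C@@H](c3cc(OC)c4c(c3)[C@H](CO[Si](C(C)C)(C(C)C)C(C)C)[C@H](c3ccc(OCc5ccccc5)c(OC)c3)O4)[C@H](C(=O)N1[C@H](Cc2ccccc2)COC1=O)CO[Si](C(C)C)(C(C)C)C(C)C | intermediate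
20 | (4R)-4-benzyl-3-[(2R,3R)-3-ArD-3-[(triethylsilyl)oxy]-2-({[tri(propan-2-yl)silyl]oxy}methyl)propanoyl]-1,3-oxazolidin-2-one | CC[Si](CC)(CC)O[C@@H](c3cc(OC)c4c(c3)[C@H](CO[Si](C(C)C)(C(C)C)C(C)C)[C@H](c3ccc(OCc5ccccc5)c(OC)c3)O4)[C@H](C(=O)N1[C@H](Cc2ccccc2)COC1=O)CO[Si](C(C)C)(C(C)C)C(C)C | intermediate
21 | (2R,3R)-3-ArD-3-[(triethylsilyl)oxy]-2-({[tri(propan-2-yl)silyl]oxy}methyl)propanoic acid | CC[Si](CC)(CC)O[C@@H](c3cc(OC)c4c(c3)[C@H](CO[Si](C(C)C)(C(C)C)C(C)C)[C@H](c3ccc(OCc5ccccc5)c(OC)c3)O4)[C@H](C(=O)O)CO[Si](C(C)C)(C(C)C)C(C)C | intermediate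
22 | (2R,3R)-3-ArD-3-[(triethylsilyl)oxy]-2-({[tri(propan-2-yl)silyl]oxy}methyl)propanoyl chloride | CC[Si](CC)(CC)O[C@@H](c3cc(OC)c4c(c3)[C@H](CO[Si](C(C)C)(C(C)C)C(C)C)[C@H](c3ccc(OCc5ccccc5)c(OC)c3)O4)[C@H](C(Cl)=O)CO[Si](C(C)C)(C(C)C)C(C)C | intermediate (not isolated)
23 | (3R,4R)-4-ArD-1-diazo-4-[(triethylsilyl)oxy]-3-({[tri(propan-2-yl)silyl]oxy}methyl)butan-2-one | CC[Si](CC)(CC)O[C@@H](c3cc(OC)c4c(c3)[C@H](CO[Si](C(C)C)(C(C)C)C(C)C)[C@H](c3ccc(OCc5ccccc5)c(OC)c3)O4)[C@H](C(=O)C=[N+]=[N-])CO[Si](C(C)C)(C(C)C)C(C)C | intermediate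
24 | (3R,4R)-4-ArD-1-diazo-4-hydroxy-3-({[tri(propan-2-yl)silyl]oxy}methyl)butan-2-one (key-step precursor) | O[C@@H](c3cc(OC)c4c(c3)[C@H](CO[Si](C(C)C)(C(C)C)C(C)C)[C@H](c3ccc(OCc5ccccc5)c(OC)c3)O4)[C@H](C(=O)C=[N+]=[N-])CO[Si](C(C)C)(C(C)C)C(C)C | intermediate
25 | (2R,3R)-2-ArD-3-({[tri(propan-2-yl)silyl]oxy}methyl)oxolan-4-one (2,3-cis; key-step product) | O=C1CO[C@@H](c3cc(OC)c4c(c3)[C@H](CO[Si](C(C)C)(C(C)C)C(C)C)[C@H](c3ccc(OCc5ccccc5)c(OC)c3)O4)[C@H]1CO[Si](C(C)C)(C(C)C)C(C)C | intermediate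
26 | (2R,3R)-2-ArD-4-methylidene-3-({[tri(propan-2-yl)silyl]oxy}methyl)oxolane | C=C1CO[C@@H](c3cc(OC)c4c(c3)[C@H](CO[Si](C(C)C)(C(C)C)C(C)C)[C@H](c3ccc(OCc5ccccc5)c(OC)c3)O4)[C@H]1CO[Si](C(C)C)(C(C)C)C(C)C | intermediate
27 | (3R,6R,7R)-6-ArD-7-({[tri(propan-2-yl)silyl]oxy}methyl)-1,5-dioxaspiro[2.4]heptane | C1[C@@]2(O1)CO[C@@H](c3cc(OC)c4c(c3)[C@H](CO[Si](C(C)C)(C(C)C)C(C)C)[C@H](c3ccc(OCc5ccccc5)c(OC)c3)O4)[C@H]2CO[Si](C(C)C)(C(C)C)C(C)C | intermediate
28 | 1-(benzyloxy)-4-bromo-2-methoxybenzene | COc1cc(Br)ccc1OCc1ccccc1 | intermediate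
29 | [4-(benzyloxy)-3-methoxyphenyl]magnesium bromide | COc1cc([Mg]Br)ccc1OCc1ccccc1 | intermediate (not isolated)
30 | (2R,3R,4S)-2-ArD-4-{[4-(benzyloxy)-3-methoxyphenyl]methyl}-3-({[tri(propan-2-yl)silyl]oxy}methyl)oxolan-4-ol | COc1cc(C[C@@]2(O)CO[C@@H](c3cc(OC)c4c(c3)[C@H](CO[Si](C(C)C)(C(C)C)C(C)C)[C@H](c3ccc(OCc5ccccc5)c(OC)c3)O4)[C@H]2CO[Si](C(C)C)(C(C)C)C(C)C)ccc1OCc1ccccc1 | intermediate
31 | (2R,3R,4S)-2-[(2R,3R)-2-[4-(benzyloxy)-3-methoxyphenyl]-3-(hydroxymethyl)-7-methoxy-2,3-dihydro-1-benzofuran-5-yl]-4-{[4-(benzyloxy)-3-methoxyphenyl]methyl}-3-(hydroxymethyl)oxolan-4-ol | COc1cc(C[C@@]2(O)CO[C@@H](c3cc(OC)c4c(c3)[C@H](CO)[C@H](c3ccc(OCc5ccccc5)c(OC)c3)O4)[C@H]2CO)ccc1OCc1ccccc1 | intermediate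
32 | (2R,3R,4S)-2-[(2R,3R)-2-(4-hydroxy-3-methoxyphenyl)-3-(hydroxymethyl)-7-methoxy-2,3-dihydro-1-benzofuran-5-yl]-4-[(4-hydroxy-3-methoxyphenyl)methyl]-3-(hydroxymethyl)oxolan-4-ol (CNP0284796.1) | COc1cc(C[C@@]2(O)CO[C@@H](c3cc(OC)c4c(c3)[C@H](CO)[C@H](c3ccc(O)c(OC)c3)O4)[C@H]2CO)ccc1O | target

**Step count and risks**

Total step count: 23. Longest linear sequence: 18 steps (from 3 through steps 2–8, 12–19 and 21–23).

The three steps most likely to fail:

1. Step 5 (carbenoid C–H insertion). The enantiofacial discrimination, or the kinetic cis preference, may be incomplete for this trisubstituted aryl ring and ethyl ester. The fallback replaces catalyst control by a classical resolution. It sets out from 8 of insufficient enantiomeric purity and comes back at 8. Acylation with (1S)-camphanic chloride (Et3N, DMAP, CH2Cl2) should give the (1S)-camphanate ester of 8, F1. The diastereomer that stems from the minor enantiomer is removed by crystallisation or chromatography, and K2CO3 in MeOH returns enantiopure 8.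

2. Step 17 (key O–H insertion). The carbenoid may be diverted (addition to the C2 aryl ring, dimerisation, capture of adventitious water), or the cis-ketone may epimerise at C3 during isolation. The fallback closes the same O1–C5 bond by ionic chemistry without a carbenoid. It sets out from 23 and comes back at 25. One equivalent of aqueous HBr in Et2O at −20 °C should convert the diazoketone into the TES-protected bromomethyl ketone F2. Buffered TBAF/AcOH then frees the hydroxy bromomethyl ketone F3. Ag2O in CH2Cl2 closes the ring by intramolecular Williamson etherification (5-exo-tet) to 25, again without touching C2 or C3.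

3. Step 19 (epoxidation). Peracid attack may not be fully face-selective, and the peracid may oxidise the electron-rich arenes. The fallback replaces direct epoxidation by dihydroxylation and ring closure. It sets out from 26 and comes back at 27. OsO4 (cat.) with N-methylmorpholine N-oxide in acetone–water should dihydroxylate the exocyclic alkene from the open face, the bulkier reagent being more sensitive to the cis substituents and inert to the arenes, to give the diol F4. Selective sulfonylation of the primary hydroxyl (TsCl, Et3N, cat. Bu2SnO) gives the monotosylate F5, and K2CO3 in MeOH closes the epoxide 27 with the tertiary C–O bond retained.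

**Further compounds**

F1 | step 5 | [(2R,3R)-2-[4-(benzyloxy)-3-methoxyphenyl]-5-bromo-7-methoxy-2,3-dihydro-1-benzofuran-3-yl]methyl (1S,4R)-4,7,7-trimethyl-3-oxo-2-oxabicyclo[2.2.1]heptane-1-carboxylate | Brc3cc(OC)c4c(c3)[C@H](COC(=O)[C@@]12CC[C@@](C)(C(=O)O1)C2(C)C)[C@H](c3ccc(OCc5ccccc5)c(OC)c3)O4
F2 | step 17 | (3R,4R)-4-ArD-1-bromo-4-[(triethylsilyl)oxy]-3-({[tri(propan-2-yl)silyl]oxy}methyl)butan-2-one | CC[Si](CC)(CC)O[C@@H](c3cc(OC)c4c(c3)[C@H](CO[Si](C(C)C)(C(C)C)C(C)C)[C@H](c3ccc(OCc5ccccc5)c(OC)c3)O4)[C@H](C(=O)CBr)CO[Si](C(C)C)(C(C)C)C(C)C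
F3 | step 17 | (3R,4R)-4-ArD-1-bromo-4-hydroxy-3-({[tri(propan-2-yl)silyl]oxy}methyl)butan-2-one | O[C@@H](c3cc(OC)c4c(c3)[C@H](CO[Si](C(C)C)(C(C)C)C(C)C)[C@H](c3ccc(OCc5ccccc5)c(OC)c3)O4)[C@H](C(=O)CBr)CO[Si](C(C)C)(C(C)C)C(C)C
F4 | step 19 | (2R,3R,4R)-2-ArD-4-(hydroxymethyl)-3-({[tri(propan-2-yl)silyl]oxy}methyl)oxolan-4-ol | OC[C@@]2(O)CO[C@@H](c3cc(OC)c4c(c3)[C@H](CO[Si](C(C)C)(C(C)C)C(C)C)[C@H](c3ccc(OCc5ccccc5)c(OC)c3)O4)[C@H]2CO[Si](C(C)C)(C(C)C)C(C)C
F5 | step 19 | [(2R,3R,4S)-2-ArD-4-hydroxy-3-({[tri(propan-2-yl)silyl]oxy}methyl)oxolan-4-yl]methyl 4-methylbenzenesulfonate | Cc1ccc(cc1)S(=O)(=O)OC[C@@]2(O)CO[C@@H](c3cc(OC)c4c(c3)[C@H](CO[Si](C(C)C)(C(C)C)C(C)C)[C@H](c3ccc(OCc5ccccc5)c(OC)c3)O4)[C@H]2CO[Si](C(C)C)(C(C)C)C(C)C
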